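The readings come from a simulation from invented constants; scatter was added.

We will follow one molecule of D through the noon flask, ask its chances at each fork, and let those chances rank the options.

| flask | J | D | Q | temperature | remark | time |
|---|---|---|---|---|---|---|
| noon | 0.10 M | 4 equiv | 5 mM | 50 °C | the very flask that is asked about, followed so far |  |
| autumn | 0.067 M | 4 equiv | 5 mM | 45 °C | run made earlier |  |
| flask | 0.10 M | 4.00 equiv | 5.00 mM | 50 °C |  | 1.0 h |

noon run (percent of the J charged)

| time / min | E / % | J / % |
|---|---|---|
| 12.0 | 29.6 | 57.8 |
| 25.0 | 29.6 | 55.8 |
| 40.0 | 29.4 | 54.4 |
| 50.0 | 29.7 | 53.3 |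
| 60.0 | 29.1 | 52.9 |

autumn run (percent of the J charged)

| time / s | E / % | J / % |
|---|---|---|
| 15.0 | 2.2 | 80.3 |
| 30.0 | 3.5 | 78.7 |
| 40.0 | 4.8 | 77.5 |
| 60.0 | 7.5 | 75.1 |
| 80.0 | 9.6 | 73.0 |

(scatter of a reading: 0.3 percentage points)

- blue: at 1.0 h add D, 100 % of the amount charged, then wait 20 min
- teal: at 1.0 h take out 90 % of the E then present, then wait 20 min
- red: change nothing and wait 20 min more
- amber: at 1.0 h raise the temperature by 15 K, then wait 20 min

- in percentages every species weighs as the J in it: one G counts as two
- as a solid, counted per litre of solution: J
- removed E is counted in
- the numbers in the tables scatter with a standard deviation of 0.3 percentage points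
- candidate steps: D + Q -> Z; 2 L -> G; L + D <-> E; J <-> L
- at the start none of J is in solution
- additions bring no volume worth counting

1. E, in percent of the J first charged, at 1.0 h
2. which option adds most E ("none" when 2 percentage points or less is all one gets) (blue / teal / red / amber / none)
3. E present, with what was taken out counted in, in percent of the J first charged, after blue
4. E present, with what was taken out counted in, in percent of the J first charged, after teal

We read the noon table first. Down the E column the values stay between 29.1 % and 29.7 %, with a scatter of 0.3 percentage points, while the J column falls from 57.8 % to 52.9 %. So J is still being consumed, but E does not follow. Across the first row, E and J leave a gap of 12.6 %, which we read as mostly dissolved L, with solid J feeding it. Solid J remains in the last row, so we take c_L as steady. In the autumn table, E is still climbing at its last reading, so we read the flat noon E beside free D as a balance at steady c_L, with the forward step pseudo-first-order in D.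

The first fork costs D hardly any of its molecules, and we book the whole of Q against D. At the second fork, a molecule of D sits either free or in E, and the odds are r, the plateau value of c_E over free c_D. From the reading at 25.0 min, we get c_E = 29.6 mM and r = 0.0810.

Red leaves r and the D pool as they are, so we expect E to stay near 29.6 %. Blue enlarges the pool, and r then gives 59.6 %; the extra 30 points is less than the J in the last row. Teal banks what is removed and re-shares the remaining D, giving 54.2 %. The autumn slope of 4.58 mM/min, read at another temperature and another charge, gives as a rough scale a plateau's worth of E in 6.47 min, which is shorter than 20 min. No run shows a plateau at another temperature, so amber stays unread.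

The forecast says 29.5 % now, blue as the best option, 59 % after blue and 53.6 % after teal, the last two lower than our figures by its allowance for lag, and it calls the flat E “equilibrium with L clamped, not a stall”.

The flask gives 29.8 % now and 59.9 % after blue, 54.6 % after teal. The gains are 30 points for blue, 25 points for teal, 0 points for red and −0.0087 points for amber, so the best option is blue.

    D + Q → Z (k = 0.960 /M/s, Ea = 48.0 kJ/mol)
    2 L → G (k = 0.00520 /M/s, Ea = 63.0 kJ/mol)
    L + D ⇌ E (K = 6.80 /M, k = 0.0400 /M/s, Ea = 49.0 kJ/mol, ΔH = 0 kJ/mol)
    J ⇌ L, rate k4*(cs4 - [L]) while solid is left; crystals form when [L] > cs4 (solubility = 12.0 mM, k = 0.720 /s)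
    (constants at 50 °C)

In the noon flask, L + D and E relax with a half-life of 0.551 min at the asked time, far shorter than 1.0 h. E stands at 29.8 % at 30.0 min and 29.8 % at 600 min, and at that later time L stands at 12.0 % and J at 4.33 %.

In a neighbouring flask, the same but with 6.80 equiv of D from the start, r gives 50.6 %. The computed result for that flask is 50.9 %.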